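The route rests on cutting the C10–C11 single bond. This splits the C52 target into two C26 halves: iodoenone 14 (β-ring C1–C6, C7–C10, C19 ester) and heptaenylboronate 28 (C11–C7' chain on the ε-ring C1'–C6'). The key step exploits that C10 is the β-carbon of the C8=O/C9=C10 enone, a vinylogous acyl position whose iodide adds to zerovalent palladium very fast, while C11 ends an electron-rich polyene. One Suzuki–Miyaura coupling, run as the last step on unprotected partners, completes the octaenone chromophore with retention of the 9E and 11E geometries and gives the target directly.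

Key step: step 18

Remark: carotenoid numbering (C1–C20, C1'–C20') is used throughout. The carbinol centres at C8 (9, 10, 12) and C9' (22) and the spiro carbon of 18 and 19 are carried as mixtures because later steps erase them.

Step 1
Reactants: 1 (4R,6R)-4-hydroxy-2,2,6-trimethylcyclohexan-1-one (actinol)
Product: 2 (4R,6R)-4-(tert-butyldimethylsilyloxy)-2,2,6-trimethylcyclohexan-1-one
Conditions: t-BuMe2SiCl, imidazole, DMF, 25 °C
Reagents that add atoms: tert-butyldimethylsilyl chloride, C[Si](C)(Cl)C(C)(C)C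
Why: Standard silyl ether formation at the only hydroxyl group leaves both stereocentres untouched and masks the alcohol for the base and hydride steps ahead.

Step 2
Reactants: 2 (4R,6R)-4-(tert-butyldimethylsilyloxy)-2,2,6-trimethylcyclohexan-1-one
Product: 4 (4R)-4-(tert-butyldimethylsilyloxy)-2,6,6-trimethylcyclohex-1-en-1-yl trifluoromethanesulfonate, via potassium enolate 3 (not isolated)
Conditions: KN(SiMe3)2, THF, −78 °C; PhNTf2, −78 to 0 °C
Reagents that add atoms: N-phenylbis(trifluoromethanesulfonimide), O=S(=O)(N(c1ccccc1)S(=O)(=O)C(F)(F)F)C(F)(F)F; KN(SiMe3)2, [K+].C[Si](C)(C)[N-][Si](C)(C)C (its potassium stays in 3 only)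
Why: The ketone can enolise only toward the methyl-bearing carbon, so enol triflate formation gives one tetrasubstituted alkenyl triflate, erases that centre and keeps the carbinol centre that becomes C3 (R).

Step 3
Reactants: 4 (4R)-4-(tert-butyldimethylsilyloxy)-2,6,6-trimethylcyclohex-1-en-1-yl trifluoromethanesulfonate; 5 (E)-2-(2-ethoxyvinyl)-4,4,5,5-tetramethyl-1,3,2-dioxaborolane
Product: 7 2-[(4R)-4-(tert-butyldimethylsilyloxy)-2,6,6-trimethylcyclohex-1-en-1-yl]acetaldehyde, via dienol ether 6 (not isolated)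
Conditions: Pd(PPh3)4 (5 mol %), K3PO4, dioxane/H2O, 80 °C; then 1 M HCl, THF, 0 °C
Reagents that add atoms: water, O
Why: Suzuki–Miyaura coupling of the hindered alkenyl triflate is followed by acid hydrolysis of the dienol ether, whose kinetic protonation at C7 gives the β,γ-unsaturated aldehyde and leaves the tetrasubstituted C5=C6 bond in the ring.

Step 4
Reactants: 7 2-[(4R)-4-(tert-butyldimethylsilyloxy)-2,6,6-trimethylcyclohex-1-en-1-yl]acetaldehyde; 8 methyl propiolate
Product: 9 methyl (2Z)-2-{1-hydroxy-2-[(4R)-4-(tert-butyldimethylsilyloxy)-2,6,6-trimethylcyclohex-1-en-1-yl]ethyl}-3-iodoprop-2-enoate (C8 epimers)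
Conditions: MgI2, CH2Cl2, 0 °C; aq NH4Cl
Reagents that add atoms: magnesium iodide, [Mg+2].[I-].[I-]
Why: In this three-component halo-aldol (β-iodo Morita–Baylis–Hillman) reaction iodide adds in conjugate fashion to the activated propiolate and the iodoallenolate meets the aldehyde on the side away from iodine, so iodine ends cis to CO2Me (Z), the geometry that later places C11 cis to C19.

Step 5
Reactants: 9 methyl (2Z)-2-{1-hydroxy-2-[(4R)-4-(tert-butyldimethylsilyloxy)-2,6,6-trimethylcyclohex-1-en-1-yl]ethyl}-3-iodoprop-2-enoate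
Product: 10 (2E)-2-(iodomethylidene)-4-[(4R)-4-(tert-butyldimethylsilyloxy)-2,6,6-trimethylcyclohex-1-en-1-yl]butane-1,3-diol
Conditions: i-Bu2AlH, CH2Cl2, −78 to −20 °C; aq potassium sodium tartrate
Reagents that add atoms: none
Why: Aluminium hydride reduction of the ester to the primary alcohol (C19) at low temperature is tolerated by alkenyl iodides and silyl ethers and keeps the alkene geometry.

Step 6
Reactants: 10 (2E)-2-(iodomethylidene)-4-[(4R)-4-(tert-butyldimethylsilyloxy)-2,6,6-trimethylcyclohex-1-en-1-yl]butane-1,3-diol; 11 (2E)-dodec-2-enoic acid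
Product: 12 (2E)-3-hydroxy-2-(iodomethylidene)-4-[(4R)-4-(tert-butyldimethylsilyloxy)-2,6,6-trimethylcyclohex-1-en-1-yl]butyl (2E)-dodec-2-enoate
Conditions: EDC·HCl, DMAP (10 mol %), CH2Cl2, 0 °C
Reagents that add atoms: none
Why: Carbodiimide (Steglich) esterification should select the primary allylic C19 hydroxyl over the hindered secondary C8 hydroxyl, and it is run cold with little DMAP so that the 2E-enoate does not deconjugate.

Step 7
Reactants: 12 (2E)-3-hydroxy-2-(iodomethylidene)-4-[(4R)-4-(tert-butyldimethylsilyloxy)-2,6,6-trimethylcyclohex-1-en-1-yl]butyl (2E)-dodec-2-enoate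
Product: 13 (2E)-2-(iodomethylidene)-3-oxo-4-[(4R)-4-(tert-butyldimethylsilyloxy)-2,6,6-trimethylcyclohex-1-en-1-yl]butyl (2E)-dodec-2-enoate
Conditions: Dess–Martin periodinane, CH2Cl2, 0 to 25 °C
Reagents that add atoms: none
Why: Dess–Martin oxidation of the secondary allylic alcohol gives the C8 ketone under nearly neutral conditions, removes the stereorandom C8 centre and should move neither the C5=C6 nor the C9=C10 bond.

Step 8
Reactants: 13 (2E)-2-(iodomethylidene)-3-oxo-4-[(4R)-4-(tert-butyldimethylsilyloxy)-2,6,6-trimethylcyclohex-1-en-1-yl]butyl (2E)-dodec-2-enoate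
Product: 14 (2E)-4-[(4R)-4-hydroxy-2,6,6-trimethylcyclohex-1-en-1-yl]-2-(iodomethylidene)-3-oxobutyl (2E)-dodec-2-enoate
Conditions: 48 % aq HF, MeCN, 0 °C
Reagents that add atoms: none
Why: Acidic fluoride desilylation is chosen because the β-iodoenone and the allylic ester tolerate acid but not nucleophilic bases such as pyridine or Bu4NF.

Step 9
Reactants: 15 2,6,6-trimethylcyclohex-2-ene-1,4-dione (ketoisophorone)
Product: 16 (4R)-4-hydroxy-2,6,6-trimethylcyclohex-2-en-1-one
Conditions: RuCl(p-cymene)[(R,R)-TsDPEN] (0.5 mol %), KOH (1 mol %), i-PrOH, 25 °C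
Reagents that add atoms: none
Why: Noyori-type asymmetric transfer hydrogenation reduces only the less hindered C4 carbonyl of the enedione, and because the alkenyl side is recognised like an aryl group the (R,R)-catalyst should set the (R)-carbinol centre, the later C3'.

Step 10
Reactants: 16 (4R)-4-hydroxy-2,6,6-trimethylcyclohex-2-en-1-one
Product: 17 (4R)-4-(triethylsilyloxy)-2,6,6-trimethylcyclohex-2-en-1-one
Conditions: Et3SiCl, imidazole, CH2Cl2, 0 °C
Reagents that add atoms: chlorotriethylsilane, CC[Si](Cl)(CC)CC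
Why: Silyl ether formation gives a group that survives organometallic and mildly basic steps yet falls off under the weak acid of step 15.

Step 11
Reactants: 17 (4R)-4-(triethylsilyloxy)-2,6,6-trimethylcyclohex-2-en-1-one
Product: 19 (6R)-6-(triethylsilyloxy)-4,8,8-trimethyl-1-oxaspiro[2.5]oct-4-ene, via lithium chlorohydrinate 18 (not isolated)
Conditions: ICH2Cl, MeLi·LiBr, THF, −78 to 25 °C
Reagents that add atoms: chloroiodomethane, ClCI; methyllithium, [Li]C (its lithium stays in 18 only)
Why: In this halomethyllithium epoxidation the small carbenoid, formed by iodine–lithium exchange in the presence of the ketone, adds 1,2 to the hindered enone at −78 °C faster than it can deprotonate the γ-position (C3'), and the chlorohydrinate closes to the spiro-epoxide on warming.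

Step 12
Reactants: 19 (6R)-6-(triethylsilyloxy)-4,8,8-trimethyl-1-oxaspiro[2.5]oct-4-ene
Product: 20 (1R,4R)-4-(triethylsilyloxy)-2,6,6-trimethylcyclohex-2-ene-1-carbaldehyde
Conditions: MgBr2·OEt2, Et2O, 0 °C
Reagents that add atoms: none
Why: In this Meinwald rearrangement the Lewis acid opens the epoxide to the tertiary allylic cation at C6' and the 1,2-hydride shift from the CH2O carbon reaches C6' pseudo-axially on the face opposite the axial C1' methyl group, which is the face of the pseudo-equatorial silyloxy group, so the formyl group should end trans to it (6'R), also the more stable arrangement.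

Step 13
Reactants: 20 (1R,4R)-4-(triethylsilyloxy)-2,6,6-trimethylcyclohex-2-ene-1-carbaldehyde
Product: 21 (3E)-4-[(1R,4R)-4-(triethylsilyloxy)-2,6,6-trimethylcyclohex-2-en-1-yl]but-3-en-2-one
Conditions: (EtO)2P(O)CH2C(O)CH3, Ba(OH)2, THF/H2O 40:1, 25 °C
Reagents that add atoms: diethyl (2-oxopropyl)phosphonate, CCOP(=O)(CC(C)=O)OCC
Why: The Horner–Wadsworth–Emmons reaction under mild Ba(OH)2 activation gives the E-enone (C7'=C8') and should be gentle enough neither to epimerise C6' nor to pull the ring double bond into conjugation.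

Step 14
Reactants: 21 (3E)-4-[(1R,4R)-4-(triethylsilyloxy)-2,6,6-trimethylcyclohex-2-en-1-yl]but-3-en-2-one
Product: 22 (1E)-3-methyl-1-[(1R,4R)-4-(triethylsilyloxy)-2,6,6-trimethylcyclohex-2-en-1-yl]penta-1,4-dien-3-ol (C9' epimers)
Conditions: CH2=CHMgBr, THF, −78 to 0 °C; aq NH4Cl
Reagents that add atoms: vinylmagnesium bromide, C=C[Mg]Br
Why: Grignard 1,2-addition to the methyl ketone, the usual behaviour of ionone-type enones, installs C10' and C11', and the new C9' centre is lost in step 15.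

Step 15
Reactants: 22 (1E)-3-methyl-1-[(1R,4R)-4-(triethylsilyloxy)-2,6,6-trimethylcyclohex-2-en-1-yl]penta-1,4-dien-3-ol
Product: 24 {(2E,4E)-5-[(1R,4R)-4-hydroxy-2,6,6-trimethylcyclohex-2-en-1-yl]-3-methylpenta-2,4-dien-1-yl}triphenylphosphonium bromide, via silylated phosphonium bromide 23 (not isolated)
Conditions: PPh3·HBr (1.15 equiv), MeOH, 0 to 25 °C; crystallisation from EtOAc
Reagents that add atoms: triphenylphosphine hydrobromide, Br.c1ccc(cc1)P(c1ccccc1)c1ccccc1
Why: Acid ionisation of the tertiary bis-allylic alcohol to a pentadienyl cation and capture by PPh3 at the open terminus (the standard SN1-type route to C15 Wittig salts) should give mainly the 9'E salt, and the small excess of acid methanolyses the triethylsilyl ether in the same flask.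

Step 16
Reactants: 25 (2E,4E,6E)-2,7-dimethylocta-2,4,6-trienedial
Product: 26 (2E,4E,6E,8E)-2,7-dimethyl-9-(4,4,5,5-tetramethyl-1,3,2-dioxaborolan-2-yl)nona-2,4,6,8-tetraenal
Conditions: Cl2CHBpin, CrCl2, LiI, THF, 25 °C; 25 in threefold excess, surplus recovered
Reagents that add atoms: 2-(dichloromethyl)-4,4,5,5-tetramethyl-1,3,2-dioxaborolane, ClC(Cl)B1OC(C)(C)C(C)(C)O1
Why: In this Takai–Utimoto-type olefination divalent chromium turns the gem-dihalide into a geminal dichromium reagent that adds to one formyl group and eliminates to the E-alkenylboronate (C11=C12), while the excess of dialdehyde holds back the double reaction.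

Step 17
Reactants: 24 {(2E,4E)-5-[(1R,4R)-4-hydroxy-2,6,6-trimethylcyclohex-2-en-1-yl]-3-methylpenta-2,4-dien-1-yl}triphenylphosphonium bromide; 26 (2E,4E,6E,8E)-2,7-dimethyl-9-(4,4,5,5-tetramethyl-1,3,2-dioxaborolan-2-yl)nona-2,4,6,8-tetraenal
Product: 28 (1R,4R)-3,5,5-trimethyl-4-[(1E,3E,5E,7E,9E,11E,13E)-3,7,12-trimethyl-14-(4,4,5,5-tetramethyl-1,3,2-dioxaborolan-2-yl)tetradeca-1,3,5,7,9,11,13-heptaen-1-yl]cyclohex-2-en-1-ol, via phosphorus ylide 27 (not isolated)
Conditions: NaOMe, MeOH/CH2Cl2, 0 to 25 °C; then n-heptane, 80 °C, dark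
Reagents that add atoms: none
Why: The Wittig reaction of the semistabilised C15 ylide with the α-methyl enal forms C11'=C12', whose sterically hindered Z isomer relaxes thermally to E as is usual for carotenoids, and the pinacol boronate and the free hydroxyl group tolerate methoxide.

Step 18
Reactants: 14 (2E)-4-[(4R)-4-hydroxy-2,6,6-trimethylcyclohex-1-en-1-yl]-2-(iodomethylidene)-3-oxobutyl (2E)-dodec-2-enoate; 28 (1R,4R)-3,5,5-trimethyl-4-[(1E,3E,5E,7E,9E,11E,13E)-3,7,12-trimethyl-14-(4,4,5,5-tetramethyl-1,3,2-dioxaborolan-2-yl)tetradeca-1,3,5,7,9,11,13-heptaen-1-yl]cyclohex-2-en-1-ol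
Product: 29 (3R,3'R,6'R)-3,3'-dihydroxy-8-oxo-7,8-dihydro-β,ε-caroten-19-yl (2E)-dodec-2-enoate (target, all-E)
Conditions: Pd(PPh3)4 (5 mol %), TlOEt (1.5 equiv, added last), degassed THF/H2O 3:1, 25 °C, dark
Reagents that add atoms: none
Why: Zerovalent palladium inserts with retention into the C10–I bond of 14, which as a vinylogous acyl iodide (β-carbon of the C8 enone) is by far the fastest site for oxidative addition; TlOEt removes iodide as insoluble TlI and activates the boronate, the C11 alkenyl group of 28 is transferred with retention, and reductive elimination forms the C10–C11 bond. The closest known reaction type is the thallium-base-accelerated Suzuki–Miyaura alkenyl–alkenyl coupling used for sensitive polyenes at room temperature. No ring is closed and no stereocentre is created; the 9E and 11E geometries are those built into 14 (step 4) and 28 (step 16), and C3, C3' and C6' lie far from the reacting centres. The step needs chemoselectivity for C–I insertion over ionisation of the allylic C19 ester and over addition of base at C10, which the activated iodide, the addition of TlOEt as last component and a reaction time of minutes should secure. The free hydroxyl groups, the enoate and the acidic C7 methylene should stay untouched under these conditions, so the coupling product is the target itself.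

Compound list
1 | (4R,6R)-4-hydroxy-2,2,6-trimethylcyclohexan-1-one (actinol) | C[C@@H]1C[C@@H](O)CC(C)(C)C1=O | starting material
2 | (4R,6R)-4-(tert-butyldimethylsilyloxy)-2,2,6-trimethylcyclohexan-1-one | C[C@@H]1C[C@@H](O[Si](C)(C)C(C)(C)C)CC(C)(C)C1=O | intermediate
3 | potassium enolate of 2 | [K+].[O-]C1=C(C)C[C@@H](O[Si](C)(C)C(C)(C)C)CC1(C)C | intermediate
4 | (4R)-4-(tert-butyldimethylsilyloxy)-2,6,6-trimethylcyclohex-1-en-1-yl trifluoromethanesulfonate | FC(F)(F)S(=O)(=O)OC1=C(C)C[C@@H](O[Si](C)(C)C(C)(C)C)CC1(C)C | intermediate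
5 | (E)-2-(2-ethoxyvinyl)-4,4,5,5-tetramethyl-1,3,2-dioxaborolane | CCO/C=C/B1OC(C)(C)C(C)(C)O1 | starting material
6 | tert-butyl{[(1R)-4-[(E)-2-ethoxyvinyl]-3,5,5-trimethylcyclohex-3-en-1-yl]oxy}dimethylsilane (dienol ether) | CCO/C=C/C1=C(C)C[C@@H](O[Si](C)(C)C(C)(C)C)CC1(C)C | intermediate
7 | 2-[(4R)-4-(tert-butyldimethylsilyloxy)-2,6,6-trimethylcyclohex-1-en-1-yl]acetaldehyde | O=CCC1=C(C)C[C@@H](O[Si](C)(C)C(C)(C)C)CC1(C)C | intermediate
8 | methyl propiolate | C#CC(=O)OC | starting material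
9 | methyl (2Z)-2-{1-hydroxy-2-[(4R)-4-(tert-butyldimethylsilyloxy)-2,6,6-trimethylcyclohex-1-en-1-yl]ethyl}-3-iodoprop-2-enoate | COC(=O)/C(=C\I)C(O)CC1=C(C)C[C@@H](O[Si](C)(C)C(C)(C)C)CC1(C)C | intermediate
10 | (2E)-2-(iodomethylidene)-4-[(4R)-4-(tert-butyldimethylsilyloxy)-2,6,6-trimethylcyclohex-1-en-1-yl]butane-1,3-diol | OC/C(=C\I)C(O)CC1=C(C)C[C@@H](O[Si](C)(C)C(C)(C)C)CC1(C)C | intermediate
11 | (2E)-dodec-2-enoic acid | CCCCCCCCC/C=C/C(=O)O | starting material
12 | (2E)-3-hydroxy-2-(iodomethylidene)-4-[(4R)-4-(tert-butyldimethylsilyloxy)-2,6,6-trimethylcyclohex-1-en-1-yl]butyl (2E)-dodec-2-enoate | CCCCCCCCC/C=C/C(=O)OC/C(=C\I)C(O)CC1=C(C)C[C@@H](O[Si](C)(C)C(C)(C)C)CC1(C)C | intermediate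
13 | (2E)-2-(iodomethylidene)-3-oxo-4-[(4R)-4-(tert-butyldimethylsilyloxy)-2,6,6-trimethylcyclohex-1-en-1-yl]butyl (2E)-dodec-2-enoate | CCCCCCCCC/C=C/C(=O)OC/C(=C\I)C(=O)CC1=C(C)C[C@@H](O[Si](C)(C)C(C)(C)C)CC1(C)C | intermediate
14 | (2E)-4-[(4R)-4-hydroxy-2,6,6-trimethylcyclohex-1-en-1-yl]-2-(iodomethylidene)-3-oxobutyl (2E)-dodec-2-enoate | CCCCCCCCC/C=C/C(=O)OC/C(=C\I)C(=O)CC1=C(C)C[C@@H](O)CC1(C)C | intermediate
15 | 2,6,6-trimethylcyclohex-2-ene-1,4-dione (ketoisophorone) | CC1=CC(=O)CC(C)(C)C1=O | starting material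
16 | (4R)-4-hydroxy-2,6,6-trimethylcyclohex-2-en-1-one | CC1=C[C@H](O)CC(C)(C)C1=O | intermediate
17 | (4R)-4-(triethylsilyloxy)-2,6,6-trimethylcyclohex-2-en-1-one | CC1=C[C@H](O[Si](CC)(CC)CC)CC(C)(C)C1=O | intermediate
18 | lithium (4R)-1-(chloromethyl)-4-(triethylsilyloxy)-2,6,6-trimethylcyclohex-2-en-1-olate | [Li+].[O-]C1(CCl)C(C)=C[C@H](O[Si](CC)(CC)CC)CC1(C)C | intermediate
19 | (6R)-6-(triethylsilyloxy)-4,8,8-trimethyl-1-oxaspiro[2.5]oct-4-ene | C1OC12C(C)=C[C@H](O[Si](CC)(CC)CC)CC2(C)C | intermediate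
20 | (1R,4R)-4-(triethylsilyloxy)-2,6,6-trimethylcyclohex-2-ene-1-carbaldehyde | O=C[C@H]1C(C)=C[C@H](O[Si](CC)(CC)CC)CC1(C)C | intermediate
21 | (3E)-4-[(1R,4R)-4-(triethylsilyloxy)-2,6,6-trimethylcyclohex-2-en-1-yl]but-3-en-2-one | CC(=O)/C=C/[C@H]1C(C)=C[C@H](O[Si](CC)(CC)CC)CC1(C)C | intermediate
22 | (1E)-3-methyl-1-[(1R,4R)-4-(triethylsilyloxy)-2,6,6-trimethylcyclohex-2-en-1-yl]penta-1,4-dien-3-ol | C=CC(C)(O)/C=C/[C@H]1C(C)=C[C@H](O[Si](CC)(CC)CC)CC1(C)C | intermediate
23 | {(2E,4E)-3-methyl-5-[(1R,4R)-4-(triethylsilyloxy)-2,6,6-trimethylcyclohex-2-en-1-yl]penta-2,4-dien-1-yl}triphenylphosphonium bromide | [Br-].c1ccccc1[P+](c1ccccc1)(c1ccccc1)C/C=C(C)/C=C/[C@H]1C(C)=C[C@H](O[Si](CC)(CC)CC)CC1(C)C | intermediate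
24 | {(2E,4E)-5-[(1R,4R)-4-hydroxy-2,6,6-trimethylcyclohex-2-en-1-yl]-3-methylpenta-2,4-dien-1-yl}triphenylphosphonium bromide | [Br-].c1ccccc1[P+](c1ccccc1)(c1ccccc1)C/C=C(C)/C=C/[C@H]1C(C)=C[C@H](O)CC1(C)C | intermediate
25 | (2E,4E,6E)-2,7-dimethylocta-2,4,6-trienedial | O=C/C(C)=C/C=C/C=C(C)/C=O | starting material
26 | (2E,4E,6E,8E)-2,7-dimethyl-9-(4,4,5,5-tetramethyl-1,3,2-dioxaborolan-2-yl)nona-2,4,6,8-tetraenal | CC1(C)OB(/C=C/C(C)=C/C=C/C=C(C)/C=O)OC1(C)C | intermediate
27 | phosphorus ylide of 24 | c1ccccc1[P+](c1ccccc1)(c1ccccc1)[CH-]/C=C(C)/C=C/[C@H]1C(C)=C[C@H](O)CC1(C)C | intermediate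
28 | (1R,4R)-3,5,5-trimethyl-4-[(1E,3E,5E,7E,9E,11E,13E)-3,7,12-trimethyl-14-(4,4,5,5-tetramethyl-1,3,2-dioxaborolan-2-yl)tetradeca-1,3,5,7,9,11,13-heptaen-1-yl]cyclohex-2-en-1-ol | CC1(C)OB(/C=C/C(C)=C/C=C/C=C(C)/C=C/C=C(C)/C=C/[C@H]2C(C)=C[C@H](O)CC2(C)C)OC1(C)C | intermediate
29 | (3R,3'R,6'R)-3,3'-dihydroxy-8-oxo-7,8-dihydro-β,ε-caroten-19-yl (2E)-dodec-2-enoate | CCCCCCCCC/C=C/C(=O)OC\C(=C/C=C/C(C)=C/C=C/C=C(C)/C=C/C=C(C)/C=C/[C@H]1C(C)=C[C@H](O)CC1(C)C)C(=O)CC1=C(C)C[C@@H](O)CC1(C)C | target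

Total step count: 18 steps. Longest linear sequence: 9 steps (steps 1–8 and 18, or steps 9–15, 17 and 18).

Steps most likely to fail

Step 18.
- What may go wrong: ethoxide or hydroxide may attack C10 of the vinylogous acyl iodide. Zerovalent palladium may ionise the allylic C19 ester once the iodide is used up. The polyenylboronate may also undergo protodeboronation.
- Fallback: boron and base are replaced by a neutral Stille coupling. It sets out from 25 and comes back at 29. CH2Br2 is lithiated with LiN(i-Pr)2 at −95 °C and quenched with Bu3SnCl to give (dibromomethyl)tributylstannane F1. F1, CrCl2 and LiI convert an excess of 25 into the stannyl tetraenal F2. Wittig reaction of 24 (through 27) with F2 gives the heptaenylstannane F3. F3 and 14 are then joined with Pd2(dba)3 and AsPh3 in DMF at 25 °C in the dark, again by forming the C10–C11 bond, to give 29.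

Step 12.
- What may go wrong: the hydride shift may show poor facial selectivity at C6'. Bromide may open the epoxide instead of the rearrangement taking place. The ring double bond may drift into conjugation with the new aldehyde.
- Fallback: the cationic event is replaced by a concerted hydroboration. It sets out from 17 and comes back at 20. Non-basic methylenation with Cp2TiMe2 (toluene, 70 °C) gives the exocyclic diene F4. 9-BBN-H adds to the 1,1-disubstituted double bond, with boron at C7' and hydrogen at C6' on the face opposite the axial C1' methyl group, to give the alkylborane F5. NaBO3 oxidation gives the primary alcohol F6, and Dess–Martin oxidation of F6 gives 20.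

Step 15.
- What may go wrong: acid may ionise the ring allylic C3' oxygen function, leading to solvolysis or dehydration. The silyl group may be lost only in part. The 9' geometry may erode.
- Fallback: the Brønsted acid is avoided. It sets out from 22 and comes back at 28. PBr3 and pyridine in Et2O at −20 °C convert 22 with allylic transposition into the primary dienyl bromide F7. PPh3 in toluene turns F7 into 23, now isolated. NaOMe converts 23 into the silylated ylide F8, which reacts with 26 to give the silylated heptaenylboronate F9. AcOH/THF/H2O at 25 °C then removes the triethylsilyl group and gives 28.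

Further compounds
F1 | step 18 | (dibromomethyl)tributylstannane | CCCC[Sn](CCCC)(CCCC)C(Br)Br
F2 | step 18 | (2E,4E,6E,8E)-2,7-dimethyl-9-(tributylstannyl)nona-2,4,6,8-tetraenal | CCCC[Sn](CCCC)(CCCC)/C=C/C(C)=C/C=C/C=C(C)/C=O
F3 | step 18 | (1R,4R)-3,5,5-trimethyl-4-[(1E,3E,5E,7E,9E,11E,13E)-3,7,12-trimethyl-14-(tributylstannyl)tetradeca-1,3,5,7,9,11,13-heptaen-1-yl]cyclohex-2-en-1-ol | CCCC[Sn](CCCC)(CCCC)/C=C/C(C)=C/C=C/C=C(C)/C=C/C=C(C)/C=C/[C@H]1C(C)=C[C@H](O)CC1(C)C
F4 | step 12 | triethyl{[(1R)-3,5,5-trimethyl-4-methylidenecyclohex-2-en-1-yl]oxy}silane | C=C1C(C)=C[C@H](O[Si](CC)(CC)CC)CC1(C)C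
F5 | step 12 | 9-{[(1R,4R)-4-(triethylsilyloxy)-2,6,6-trimethylcyclohex-2-en-1-yl]methyl}-9-borabicyclo[3.3.1]nonane | C(B1C2CCCC1CCC2)[C@H]1C(C)=C[C@H](O[Si](CC)(CC)CC)CC1(C)C
F6 | step 12 | [(1R,4R)-4-(triethylsilyloxy)-2,6,6-trimethylcyclohex-2-en-1-yl]methanol | OC[C@H]1C(C)=C[C@H](O[Si](CC)(CC)CC)CC1(C)C
F7 | step 15 | {[(1R,4R)-4-[(1E,3E)-5-bromo-3-methylpenta-1,3-dien-1-yl]-3,5,5-trimethylcyclohex-2-en-1-yl]oxy}triethylsilane | BrC/C=C(C)/C=C/[C@H]1C(C)=C[C@H](O[Si](CC)(CC)CC)CC1(C)C
F8 | step 15 | phosphorus ylide of 23 | c1ccccc1[P+](c1ccccc1)(c1ccccc1)[CH-]/C=C(C)/C=C/[C@H]1C(C)=C[C@H](O[Si](CC)(CC)CC)CC1(C)C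
F9 | step 15 | triethylsilyl ether of 28 | CC1(C)OB(/C=C/C(C)=C/C=C/C=C(C)/C=C/C=C(C)/C=C/[C@H]2C(C)=C[C@H](O[Si](CC)(CC)CC)CC2(C)C)OC1(C)C
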